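Readings and results were generated by integration with made-up constants, noise included.

Against side product plus waste, left-handed product stood at 0.451 in the last reading of Tuesday's run, about half. This is the capture ratio: left-handed product made over material lost through the achiral form. Dividing one rate by the other takes out the clock but not c(partner), which falls during a run, and the same ratio stood at 0.944 in the first reading of Tuesday's run. So it is the ratio of a finished run that is carried to the next flask, and as a rough scale.

in all of them: left-handed substrate 20 mM; right-handed substrate 20 mM
- Tuesday's: partner 90 mM; run made earlier
- flask: partner 60.0 mM; time 10 h

Tuesday's run (percent of the left-handed substrate and right-handed substrate together charged)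

| time / h | left-handed substrate / % | left-handed product / % | side product / % | waste / % |
|---|---|---|---|---|
| 0.200 | 26.9 | 13.6 | 13.2 | 1.2 |
| 0.667 | 9.4 | 23.6 | 35.1 | 7.0 |
| 1.00 | 6.8 | 27.2 | 45.0 | 6.0 |
| 1.50 | 2.7 | 28.4 | 52.2 | 8.0 |
| 2.50 | 0 | 31.8 | 56.2 | 9.4 |
| 3.00 | 2.2 | 29.5 | 57.5 | 7.9 |

(standard deviation of a reading: 1 percentage point)

- partner is single-handed; left-handed substrate and right-handed substrate are mirror images of each other, charged as a racemate, each of them at the stated concentration
- the numbers in the tables scatter by 1 percentage point (one standard deviation)
- candidate steps: achiral form -> side product; partner -> decomposed reagent; partner + left-handed substrate -> left-handed product; right-handed substrate <-> achiral form; left-handed substrate <-> achiral form; partner + right-handed substrate -> right-handed product; achiral form -> waste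
- the reaction counts as stopped when no species that holds the left-handed substrate and right-handed substrate together changes by six tenths of a point or more over the second half of the time
- the handed part of partner does not stay in what it makes, so the products of the two hands are mirror images too
- a reading of left-handed substrate is of its free form alone

1. why nothing more happens at 10 h, or that something still does (all of the left-handed substrate has reacted / forward and back rates have come level / it is still moving)
2. share of the left-handed substrate and right-handed substrate together used up at 10 h
3. left-handed product at 10 h, in percent of the left-handed substrate and right-handed substrate together charged
4. side product at 10 h, in percent of the left-handed substrate and right-handed substrate together charged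
5. waste at 10 h, in percent of the left-handed substrate and right-handed substrate together charged

Note for the bench: the flask holds both substrates, with partner capturing them while the achiral form bleeds them away. Free left-handed substrate fell at 1.77 h⁻¹ on Tuesday, a half-life of 0.392 h, much shorter than 10 h. The flask should therefore hold no substrate on arrival, and waiting longer gains nothing. The partner charge is what must not be altered. Capture carries c(partner) to the first power and the losses from the achiral form do not carry it, so the reckoning here scales the ratio with the charge, to 0.301 at 60.0 mM. Neglecting right-handed product, that puts left-handed product at 23.1%.

The forecast gave all of the left-handed substrate has reacted, conversion 100%, left-handed product 25%, side product 65% and waste 10%, reasoning that “the partner takes only the left hand, and the rest leaks through the achiral form”.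

The flask at 10 h gives all of the left-handed substrate has reacted, with conversion >99.9%, left-handed product 22.9%, side product 64.5% and waste 11.1%.

    achiral form → side product (k = 0.110 min⁻¹)
    partner → decomposed reagent (k = 0.0100 min⁻¹)
    partner + left-handed substrate → left-handed product (k = 0.390 L mol⁻¹ min⁻¹)
    right-handed substrate ⇌ achiral form (K = 0.580, k = 0.0540 min⁻¹)
    left-handed substrate ⇌ achiral form (K = 0.580, k = 0.0540 min⁻¹)
    partner + right-handed substrate → right-handed product (k = 0.0200 L mol⁻¹ min⁻¹)
    achiral form → waste (k = 0.0190 min⁻¹)

The capture ratio of the flask comes to 0.303 against the reckoned 0.301, while left-handed substrate and achiral form relax with a half-life of 0.0785 h, far shorter than the 1.2 h half-life of partner by its decomposition. The neighbouring flask with 24 mM of partner was reckoned at 0.120 and stands at 0.123, but the one with 240 mM was reckoned at 1.20 and stands at 1.02.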